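**Plan**

- Retrosynthesis: the C-6 ester C–O bond is cut first (acid 26 + core alcohol 17). The C-6–C-7 and C-4a–C-8a bonds of the decalin core are then cut together, which leads back to the open-chain allylic sulfone/(Z)-enoate 7 built on a D-threitol acetonide.
- Enabling feature: in ring B, C-7/C-8/C-8a is an allyl unit and C-4a/C-5/C-6 is an acrylate unit (quaternary C-4a = β-carbon, C-6 = acyl carbon), and C-4a–C-8a is also the fusion bond of ring A. A sulfone-stabilised allyl anion can therefore add through C-8a to C-4a (closing ring A) and then through C-7 to C-6 (closing ring B).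
- Forward order: the two arms of the chain are attached (allyl, then (Z)-enoate, then the sulfone by cross-metathesis), followed by the bicyclisation, desulfonylation, dehydrogenation to the dienone, C-5 methyl, C-6 alcohol, esterification, deprotection and oxidation at C-2.
- Stereochemistry: C-3 comes from D-threitol. C-4a is set in the cascade (chair with equatorial acetonide oxygens and 1,3-allylic strain of the (Z)-enoate). C-5 and C-6 are set by hydrogenation and hydride delivery anti to the angular methyl. C-6′/C-7′ come from an Evans syn-aldol with the (R)-auxiliary, and the (E,E)-diene from a Horner–Wadsworth–Emmons olefination.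

Key step: step 6

Remark: locants C-1 to C-8a are those of the naphthalen-2(3H)-one core of the target (C-2 ketone, C-3 carbinol, C-4a quaternary carbon, C-5 CHMe, C-6 ester-bearing carbon). Compounds 1, 6, 18, 19 and 24 are taken as commercially available. The C-2 configuration carried by the acetonide is auxiliary and is erased in step 20.

**Route**

Step 1
Reactants: 1 1,4-di-O-tosyl-2,3-O-isopropylidene-D-threitol [(4R,5R)-ditosylate]
Product: 2 [(4R,5R)-2,2-dimethyl-5-(prop-2-en-1-yl)-1,3-dioxolan-4-yl]methyl 4-methylbenzenesulfonate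
Conditions: CH2=CHMgBr (1.1 equiv), CuI (10 mol%), THF, −30 → 0 °C
Reagents that add atoms: vinylmagnesium bromide C=C[Mg]Br
Why: Copper-catalysed SN2 displacement of a primary tosylate by the vinyl Grignard reagent; the two tosylates of C2-symmetric 1 are equivalent, so monosubstitution (unreacted 1 being recovered) should give one product with both stereocentres untouched.

Step 2
Reactants: 2 [(4R,5R)-2,2-dimethyl-5-(prop-2-en-1-yl)-1,3-dioxolan-4-yl]methyl 4-methylbenzenesulfonate
Product: 3 (4R,5R)-2,2-dimethyl-4-(prop-2-en-1-yl)-5-(prop-2-yn-1-yl)-1,3-dioxolane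
Conditions: LiC≡CH·H2NCH2CH2NH2, DMSO, 15 → 20 °C
Reagents that add atoms: lithium acetylide (ethylenediamine complex) [Li]C#C
Why: SN2 alkylation of the acetylide by the remaining primary tosylate; no stereocentre is involved.

Step 3
Reactants: 3 (4R,5R)-2,2-dimethyl-4-(prop-2-en-1-yl)-5-(prop-2-yn-1-yl)-1,3-dioxolane
Product: 4 methyl 4-[(4R,5R)-2,2-dimethyl-5-(prop-2-en-1-yl)-1,3-dioxolan-4-yl]but-2-ynoate
Conditions: n-BuLi, THF, −78 °C; then ClCO2Me, −78 → 0 °C
Reagents that add atoms: methyl chloroformate COC(=O)Cl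
Why: Deprotonation of the terminal alkyne and C-acylation of the lithium acetylide by the chloroformate (alkynoate synthesis).

Step 4
Reactants: 4 methyl 4-[(4R,5R)-2,2-dimethyl-5-(prop-2-en-1-yl)-1,3-dioxolan-4-yl]but-2-ynoate
Product: 5 methyl (2Z)-4-[(4R,5R)-2,2-dimethyl-5-(prop-2-en-1-yl)-1,3-dioxolan-4-yl]-3-methylbut-2-enoate
Conditions: Me2CuLi (1.3 equiv), THF, −78 °C; MeOH then aq. NH4Cl at −78 °C
Reagents that add atoms: lithium dimethylcuprate [Li+].C[Cu-]C
Why: Syn carbocupration (conjugate addition) of the alkynoate and low-temperature protonation of the alkenylcuprate place the new methyl cis to H, which should give the (Z)-β,β-disubstituted enoate (ester cis to the CH2 arm) stereospecifically.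

Step 5
Reactants: 5 methyl (2Z)-4-[(4R,5R)-2,2-dimethyl-5-(prop-2-en-1-yl)-1,3-dioxolan-4-yl]-3-methylbut-2-enoate; 6 allyl phenyl sulfone
Product: 7 methyl (2Z)-4-{(4R,5R)-2,2-dimethyl-5-[(2E)-4-(phenylsulfonyl)but-2-en-1-yl]-1,3-dioxolan-4-yl}-3-methylbut-2-enoate
Conditions: 6 (3 equiv), second-generation Grubbs catalyst [RuCl2(=CHPh)(PCy3)(H2IMes)] (5 mol%), CH2Cl2, 40 °C
Reagents that add atoms: none
Why: Olefin cross-metathesis of the monosubstituted alkene with excess allyl sulfone should give the (E)-allylic sulfone, the trisubstituted electron-poor enoate being inert.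

Step 6
Reactants: 7 methyl (2Z)-4-{(4R,5R)-2,2-dimethyl-5-[(2E)-4-(phenylsulfonyl)but-2-en-1-yl]-1,3-dioxolan-4-yl}-3-methylbut-2-enoate
Product: 9 (2R,3R,4aR)-2,3-(isopropylidenedioxy)-4a-methyl-7-(phenylsulfonyl)-1,2,3,4,4a,5-hexahydronaphthalen-6(7H)-one, via vinyl sulfone ester 8 (not isolated)
Conditions: LiN(SiMe3)2 (1.05 equiv), THF, −78 → −20 °C; then LiN(SiMe3)2 (1.2 equiv), −20 → 20 °C; aq. NH4Cl, −78 °C
Reagents that add atoms: none
Why: Proposed new method: deprotonation of the allylic sulfone gives a delocalised C-7/C-8/C-8a anion whose γ-carbon C-8a adds to C-4a of the (Z)-enoate (6-exo-trig conjugate addition, ring A); proton transfer from C-8a–H then regenerates the sulfonyl allyl anion, whose α-carbon C-7 acylates the ester carbonyl C-6 (6-exo-trig Dieckmann-type closure, ring B) with loss of methoxide, the stabilised β-keto sulfone enolate being the thermodynamic sink. The closest known reaction types are the Hauser–Kraus annulation (sulfone-anion Michael addition followed by Dieckmann condensation) and γ-selective conjugate additions of lithiated allylic sulfones; the one-pot intramolecular double closure of an acyclic allyl sulfone/enoate is new. The only stereocentre created and kept, C-4a, is set in a chair transition state in which the trans-acetonide holds O-2 and O-3 equatorial and 1,3-allylic strain between the ester (cis to C-4 in the (Z)-enoate) and C-3 forces the acceptor alkene pseudo-equatorial and the methyl pseudo-axial, that is trans to O-3 (4aR); C-8a becomes sp2 and the C-7 centre is removed in step 7. γ- over α-attack in the first closure is enforced by ring size (six- against eight-membered), and deprotonation at the sulfone (more acidic than the enoate γ-CH2) with one equivalent of base at −78 °C should avoid vinylogous β-elimination of the acetonide oxygen.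

Step 7
Reactants: 9 (2R,3R,4aR)-2,3-(isopropylidenedioxy)-4a-methyl-7-(phenylsulfonyl)-1,2,3,4,4a,5-hexahydronaphthalen-6(7H)-one
Product: 10 (2R,3R,4aR)-2,3-(isopropylidenedioxy)-4a-methyl-1,2,3,4,4a,5-hexahydronaphthalen-6(7H)-one
Conditions: SmI2 (2.5 equiv), THF/MeOH, −78 °C
Reagents that add atoms: none
Why: Single-electron reductive cleavage of the α-keto (and allylic) C–S bond by divalent samarium gives the samarium dienolate, which methanol protonates to the β,γ-unsaturated ketone without touching a stereocentre.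

Step 8
Reactants: 10 (2R,3R,4aR)-2,3-(isopropylidenedioxy)-4a-methyl-1,2,3,4,4a,5-hexahydronaphthalen-6(7H)-one
Product: 12 (2R,3R,4aR)-2,3-(isopropylidenedioxy)-4a-methyl-3,4,4a,5-tetrahydronaphthalen-6(2H)-one, via silyl dienol ether 11 (not isolated)
Conditions: LiN(SiMe3)2, Me3SiCl, THF, −78 °C; then DDQ, 2,4,6-collidine, CH2Cl2, 0 °C
Reagents that add atoms: none
Why: Deprotonation at the doubly activated C-7 gives the linear 6-silyloxy diene, and hydride abstraction by DDQ at the terminal allylic C-1 (dehydrogenation of a dienol ether to a linear dienone) should deliver the C-7=C-8/C-8a=C-1 dienone.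

Step 9
Reactants: 12 (2R,3R,4aR)-2,3-(isopropylidenedioxy)-4a-methyl-3,4,4a,5-tetrahydronaphthalen-6(2H)-one
Product: 15 (2R,3R,4aS)-2,3-(isopropylidenedioxy)-4a-methyl-5-methylidene-3,4,4a,5-tetrahydronaphthalen-6(2H)-one (same geometry at C-4a; descriptor changes by priority only), via Mannich base 13 (not isolated), via ammonium iodide 14 (not isolated)
Conditions: LiN(iPr)2, THF, −78 °C; CH2=NMe2+ I−, −78 → 20 °C; then MeI, CH2Cl2; then aq. NaHCO3, 20 °C
Reagents that add atoms: N,N-dimethylmethyleneiminium iodide C=[N+](C)C.[I-]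
Why: Kinetic enolate formation at C-5 (the only α-CH2 left), Mannich aminomethylation, N-methylation and base-induced loss of trimethylamine (α-methylenation of a ketone).

Step 10
Reactants: 15 (2R,3R,4aS)-2,3-(isopropylidenedioxy)-4a-methyl-5-methylidene-3,4,4a,5-tetrahydronaphthalen-6(2H)-one
Product: 16 (2R,3R,4aR,5R)-2,3-(isopropylidenedioxy)-4a,5-dimethyl-3,4,4a,5-tetrahydronaphthalen-6(2H)-one
Conditions: H2 (1 atm), RhCl(PPh3)3 (10 mol%), benzene, 20 °C
Reagents that add atoms: none
Why: Homogeneous hydrogenation with RhCl(PPh3)3 is selective for the unhindered 1,1-disubstituted exocyclic alkene over the ring dienone alkenes, and hydrogen delivery to the face opposite the adjacent angular C-4a methyl should set C-5 with its methyl cis to that methyl (5R).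

Step 11
Reactants: 16 (2R,3R,4aR,5R)-2,3-(isopropylidenedioxy)-4a,5-dimethyl-3,4,4a,5-tetrahydronaphthalen-6(2H)-one
Product: 17 (2R,3R,4aR,5R,6S)-2,3-(isopropylidenedioxy)-4a,5-dimethyl-2,3,4,4a,5,6-hexahydronaphthalen-6-ol
Conditions: NaBH4, CeCl3·7H2O, MeOH, −78 → −40 °C
Reagents that add atoms: none
Why: Luche 1,2-reduction of the dienone; hydride attack from the face opposite the C-4a and C-5 methyl groups should give the 6S alcohol (hydroxyl cis to both methyls).

Step 12
Reactants: 18 (R)-4-benzyl-3-propionyloxazolidin-2-one; 19 acetaldehyde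
Product: 20 (R)-4-benzyl-3-[(2R,3S)-3-hydroxy-2-methylbutanoyl]oxazolidin-2-one
Conditions: Bu2BOTf, iPr2NEt, CH2Cl2, −78 → 0 °C; 19, −78 → 0 °C; then MeOH, pH 7 buffer, H2O2, 0 °C
Reagents that add atoms: none
Why: Evans syn-aldol reaction through the (Z)-boron enolate in a closed chair transition state; the (R)-auxiliary should give the (2R,3S) adduct.

Step 13
Reactants: 20 (R)-4-benzyl-3-[(2R,3S)-3-hydroxy-2-methylbutanoyl]oxazolidin-2-one
Product: 21 (2R,3S)-3-hydroxy-N-methoxy-N,2-dimethylbutanamide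
Conditions: MeNHOMe·HCl, AlMe3, CH2Cl2, −20 → 20 °C
Reagents that add atoms: N,O-dimethylhydroxylamine hydrochloride CNOC.Cl
Why: Aluminium amide aminolysis of the imide to the N-methoxy-N-methyl amide with release of the auxiliary, without touching the stereocentres.

Step 14
Reactants: 21 (2R,3S)-3-hydroxy-N-methoxy-N,2-dimethylbutanamide
Product: 22 (2R,3S)-N-methoxy-N,2-dimethyl-3-[(triethylsilyl)oxy]butanamide
Conditions: Et3SiCl, imidazole, CH2Cl2, 0 → 20 °C
Reagents that add atoms: chlorotriethylsilane CC[Si](Cl)(CC)CC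
Why: Silylation of the secondary alcohol; the triethylsilyl ether is chosen so that it is removed in the mild acid step 19.

Step 15
Reactants: 22 (2R,3S)-N-methoxy-N,2-dimethyl-3-[(triethylsilyl)oxy]butanamide
Product: 23 (2R,3S)-2-methyl-3-[(triethylsilyl)oxy]butanal
Conditions: iBu2AlH, THF, −78 °C
Reagents that add atoms: none
Why: Hydride reduction of the N-methoxy-N-methyl amide stops at the aldehyde through the chelated tetrahedral intermediate, and the low temperature protects the α-stereocentre.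

Step 16
Reactants: 23 (2R,3S)-2-methyl-3-[(triethylsilyl)oxy]butanal; 24 triethyl 4-phosphonocrotonate
Product: 25 ethyl (2E,4E,6S,7S)-6-methyl-7-[(triethylsilyl)oxy]octa-2,4-dienoate
Conditions: 24, LiN(SiMe3)2, THF, −78 °C; then 23, −78 → 0 °C; aq. NH4Cl
Reagents that add atoms: none
Why: Vinylogous Horner–Wadsworth–Emmons olefination with the lithiated phosphonocrotonate should give the (2E,4E)-dienoate without epimerising C-6.

Step 17
Reactants: 25 ethyl (2E,4E,6S,7S)-6-methyl-7-[(triethylsilyl)oxy]octa-2,4-dienoate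
Product: 26 (2E,4E,6S,7S)-6-methyl-7-[(triethylsilyl)oxy]octa-2,4-dienoic acid
Conditions: LiOH·H2O, THF/MeOH/H2O, 0 → 20 °C; then dilute HCl to pH 4, 0 °C
Reagents that add atoms: lithium hydroxide [Li+].[OH-]
Why: Saponification of the ethyl ester under mild conditions that the secondary silyl ether should survive.

Step 18
Reactants: 17 (2R,3R,4aR,5R,6S)-2,3-(isopropylidenedioxy)-4a,5-dimethyl-2,3,4,4a,5,6-hexahydronaphthalen-6-ol; 26 (2E,4E,6S,7S)-6-methyl-7-[(triethylsilyl)oxy]octa-2,4-dienoic acid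
Product: 27 (2R,3R,4aR,5R,6S)-2,3-(isopropylidenedioxy)-4a,5-dimethyl-2,3,4,4a,5,6-hexahydronaphthalen-6-yl (2E,4E,6S,7S)-6-methyl-7-[(triethylsilyl)oxy]octa-2,4-dienoate
Conditions: 26, 2,4,6-trichlorobenzoyl chloride, Et3N, THF, 20 °C; then 17, DMAP, toluene, 20 °C
Reagents that add atoms: none
Why: Yamaguchi esterification through the mixed anhydride; the C-6 alcohol is the only free hydroxyl and its configuration is retained because the C–O bond is not broken.

Step 19
Reactants: 27 (2R,3R,4aR,5R,6S)-2,3-(isopropylidenedioxy)-4a,5-dimethyl-2,3,4,4a,5,6-hexahydronaphthalen-6-yl (2E,4E,6S,7S)-6-methyl-7-[(triethylsilyl)oxy]octa-2,4-dienoate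
Product: 28 (2R,3R,4aR,5R,6S)-2,3-dihydroxy-4a,5-dimethyl-2,3,4,4a,5,6-hexahydronaphthalen-6-yl (2E,4E,6S,7S)-7-hydroxy-6-methylocta-2,4-dienoate
Conditions: AcOH/THF/H2O (3:1:1), 35 °C
Reagents that add atoms: none
Why: Mild aqueous acid hydrolysis should remove the strained trans-fused acetonide and the triethylsilyl ether in one operation, the conditions being kept mild to spare the allylic ester.

Step 20
Reactants: 28 (2R,3R,4aR,5R,6S)-2,3-dihydroxy-4a,5-dimethyl-2,3,4,4a,5,6-hexahydronaphthalen-6-yl (2E,4E,6S,7S)-7-hydroxy-6-methylocta-2,4-dienoate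
Product: 29 (3R,4aR,5R,6S)-3-hydroxy-4a,5-dimethyl-2-oxo-2,3,4,4a,5,6-hexahydronaphthalen-6-yl (2E,4E,6S,7S)-7-hydroxy-6-methylocta-2,4-dienoate (target)
Conditions: MnO2 (activated, excess), CH2Cl2, 20 °C
Reagents that add atoms: none
Why: Activated MnO2 oxidises only the allylic (dienylic) C-2 alcohol; the C-3 and side-chain alcohols are not allylic and should remain, which gives the α-hydroxy dienone with C-3 (from D-threitol) intact.

**Compound list**

1 | 1,4-di-O-tosyl-2,3-O-isopropylidene-D-threitol, (4R,5R) | Cc1ccc(cc1)S(=O)(=O)OC[C@H]2OC(C)(C)O[C@@H]2COS(=O)(=O)c3ccc(C)cc3 | starting material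
2 | [(4R,5R)-2,2-dimethyl-5-(prop-2-en-1-yl)-1,3-dioxolan-4-yl]methyl 4-methylbenzenesulfonate | C=CC[C@H]1OC(C)(C)O[C@@H]1COS(=O)(=O)c1ccc(C)cc1 | intermediate
3 | (4R,5R)-2,2-dimethyl-4-(prop-2-en-1-yl)-5-(prop-2-yn-1-yl)-1,3-dioxolane | C=CC[C@H]1OC(C)(C)O[C@@H]1CC#C | intermediate
4 | methyl 4-[(4R,5R)-2,2-dimethyl-5-(prop-2-en-1-yl)-1,3-dioxolan-4-yl]but-2-ynoate | C=CC[C@H]1OC(C)(C)O[C@@H]1CC#CC(=O)OC | intermediate
5 | methyl (2Z)-4-[(4R,5R)-2,2-dimethyl-5-(prop-2-en-1-yl)-1,3-dioxolan-4-yl]-3-methylbut-2-enoate | C=CC[C@H]1OC(C)(C)O[C@@H]1C/C(C)=C\C(=O)OC | intermediate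
6 | allyl phenyl sulfone | C=CCS(=O)(=O)c1ccccc1 | starting material
7 | methyl (2Z)-4-{(4R,5R)-2,2-dimethyl-5-[(2E)-4-(phenylsulfonyl)but-2-en-1-yl]-1,3-dioxolan-4-yl}-3-methylbut-2-enoate | O=S(=O)(c1ccccc1)C/C=C/C[C@H]2OC(C)(C)O[C@@H]2C/C(C)=C\C(=O)OC | intermediate
8 | vinyl sulfone ester: methyl [(2R,3R,4aR)-2,3-(isopropylidenedioxy)-4a-methyl-8a-[(E)-2-(phenylsulfonyl)ethenyl]cyclohexan-4a-yl]acetate (ring A only, core locants, C-8a epimers) | COC(=O)C[C@@]1(C)C[C@H]2OC(C)(C)O[C@@H]2CC1/C=C/S(=O)(=O)c3ccccc3 | intermediate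
9 | (2R,3R,4aR)-2,3-(isopropylidenedioxy)-4a-methyl-7-(phenylsulfonyl)-1,2,3,4,4a,5-hexahydronaphthalen-6(7H)-one (C-7 epimers) | O=C1C(S(=O)(=O)c2ccccc2)C=C3C[C@H]4OC(C)(C)O[C@@H]4C[C@]3(C)C1 | intermediate
10 | (2R,3R,4aR)-2,3-(isopropylidenedioxy)-4a-methyl-1,2,3,4,4a,5-hexahydronaphthalen-6(7H)-one | O=C1CC=C2C[C@H]3OC(C)(C)O[C@@H]3C[C@]2(C)C1 | intermediate
11 | silyl dienol ether: (2R,3R,4aR)-2,3-(isopropylidenedioxy)-4a-methyl-6-(trimethylsilyloxy)-1,2,3,4,4a,5-hexahydronaphthalene | C[Si](C)(C)OC1=CC=C2C[C@H]3OC(C)(C)O[C@@H]3C[C@]2(C)C1 | intermediate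
12 | (2R,3R,4aR)-2,3-(isopropylidenedioxy)-4a-methyl-3,4,4a,5-tetrahydronaphthalen-6(2H)-one | O=C1C=CC2=C[C@H]3OC(C)(C)O[C@@H]3C[C@]2(C)C1 | intermediate
13 | Mannich base: 5-[(dimethylamino)methyl] derivative of 12 (C-5 epimers) | O=C1C=CC2=C[C@H]3OC(C)(C)O[C@@H]3C[C@]2(C)C1CN(C)C | intermediate
14 | ammonium iodide: 5-[(trimethylammonio)methyl] derivative of 12, iodide | O=C1C=CC2=C[C@H]3OC(C)(C)O[C@@H]3C[C@]2(C)C1C[N+](C)(C)C.[I-] | intermediate
15 | (2R,3R,4aS)-2,3-(isopropylidenedioxy)-4a-methyl-5-methylidene-3,4,4a,5-tetrahydronaphthalen-6(2H)-one | O=C1C=CC2=C[C@H]3OC(C)(C)O[C@@H]3C[C@]2(C)C1=C | intermediate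
16 | (2R,3R,4aR,5R)-2,3-(isopropylidenedioxy)-4a,5-dimethyl-3,4,4a,5-tetrahydronaphthalen-6(2H)-one | O=C1C=CC2=C[C@H]3OC(C)(C)O[C@@H]3C[C@]2(C)[C@H]1C | intermediate
17 | (2R,3R,4aR,5R,6S)-2,3-(isopropylidenedioxy)-4a,5-dimethyl-2,3,4,4a,5,6-hexahydronaphthalen-6-ol | O[C@H]1C=CC2=C[C@H]3OC(C)(C)O[C@@H]3C[C@]2(C)[C@H]1C | intermediate
18 | (R)-4-benzyl-3-propionyloxazolidin-2-one | CCC(=O)N1[C@H](Cc2ccccc2)COC1=O | starting material
19 | acetaldehyde | CC=O | starting material
20 | (R)-4-benzyl-3-[(2R,3S)-3-hydroxy-2-methylbutanoyl]oxazolidin-2-one | C[C@H](O)[C@@H](C)C(=O)N1[C@H](Cc2ccccc2)COC1=O | intermediate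
21 | (2R,3S)-3-hydroxy-N-methoxy-N,2-dimethylbutanamide | C[C@H](O)[C@@H](C)C(=O)N(C)OC | intermediate
22 | (2R,3S)-N-methoxy-N,2-dimethyl-3-[(triethylsilyl)oxy]butanamide | C[C@H](O[Si](CC)(CC)CC)[C@@H](C)C(=O)N(C)OC | intermediate
23 | (2R,3S)-2-methyl-3-[(triethylsilyl)oxy]butanal | C[C@H](O[Si](CC)(CC)CC)[C@@H](C)C=O | intermediate
24 | triethyl 4-phosphonocrotonate | CCOC(=O)/C=C/CP(=O)(OCC)OCC | starting material
25 | ethyl (2E,4E,6S,7S)-6-methyl-7-[(triethylsilyl)oxy]octa-2,4-dienoate | C[C@H](O[Si](CC)(CC)CC)[C@@H](C)/C=C/C=C/C(=O)OCC | intermediate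
26 | (2E,4E,6S,7S)-6-methyl-7-[(triethylsilyl)oxy]octa-2,4-dienoic acid | C[C@H](O[Si](CC)(CC)CC)[C@@H](C)/C=C/C=C/C(=O)O | intermediate
27 | (2R,3R,4aR,5R,6S)-2,3-(isopropylidenedioxy)-4a,5-dimethyl-2,3,4,4a,5,6-hexahydronaphthalen-6-yl (2E,4E,6S,7S)-6-methyl-7-[(triethylsilyl)oxy]octa-2,4-dienoate | C[C@H](O[Si](CC)(CC)CC)[C@@H](C)/C=C/C=C/C(=O)O[C@H]1C=CC2=C[C@H]3OC(C)(C)O[C@@H]3C[C@]2(C)[C@H]1C | intermediate
28 | (2R,3R,4aR,5R,6S)-2,3-dihydroxy-4a,5-dimethyl-2,3,4,4a,5,6-hexahydronaphthalen-6-yl (2E,4E,6S,7S)-7-hydroxy-6-methylocta-2,4-dienoate | C[C@H](O)[C@@H](C)/C=C/C=C/C(=O)O[C@H]1C=CC2=C[C@@H](O)[C@H](O)C[C@]2(C)[C@H]1C | intermediate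
29 | (3R,4aR,5R,6S)-3-hydroxy-4a,5-dimethyl-2-oxo-2,3,4,4a,5,6-hexahydronaphthalen-6-yl (2E,4E,6S,7S)-7-hydroxy-6-methylocta-2,4-dienoate | C[C@H](O)[C@@H](C)/C=C/C=C/C(=O)O[C@H]1C=CC2=CC(=O)[C@H](O)C[C@]2(C)[C@H]1C | target

**Step count and risks**

Total step count: 20. Longest linear sequence: 14 (steps 1–11 and 18–20).

Steps most likely to fail:

1. Step 6 (Proposed new method). The sequence may stop after the first ring closure because the proton shift from C-8a is slow. The anion of 7 may instead be lost through deprotonation at the enoate γ-CH2 with opening of the acetonide, or the conjugate addition may show poor facial selectivity. Fallback (from 7, back at 9; known reaction types only): the two ring closures are run as separate operations. Treatment of 7 with one equivalent of LiN(SiMe3)2 at −78 → −20 °C and a proton quench should allow isolation of the vinyl sulfone ester 8 (conjugate addition of a sulfone-stabilised carbanion). Catalytic DBU in MeCN should then move the double bond out of conjugation with sulfur to give the allylic sulfone ester F1 (base-mediated vinyl-to-allyl sulfone isomerisation). The α-sulfonyl carbanion of F1 (LiN(SiMe3)2, THF, 0 → 40 °C) is then acylated by the ester in a conventional sulfone Dieckmann condensation to give 9.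

2. Step 10. The hydrogenation may over-reduce the ring dienone, or hydrogen may be delivered with poor facial selectivity at C-5. Fallback (from 12, back at 16): the methyl group is introduced by enolate alkylation instead. LiN(iPr)2 and MeI at −78 °C should give the 5-epi ketone F2 (alkylation anti to the angular methyl). A second deprotonation with LiN(iPr)2, followed by kinetic protonation of the cross-conjugated enolate with 2,6-di-tert-butylphenol at −78 °C from the face opposite the C-4a methyl, should give 16.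

3. Step 19. The acid needed to open the acetonide may ionise the dienylic C-6 ester, with solvolysis or allylic transposition. Fallback (from 16, back at 28): the acetonide is exchanged for fluoride-labile groups before the ester is made. Aqueous AcOH at 50 °C on the robust dienone 16 should give the diol F3. Et3SiOTf and 2,6-lutidine give the bis(triethylsilyl) ether F4. Luche reduction (NaBH4, CeCl3·7H2O) gives the dienol F5, and Yamaguchi esterification with 26 gives the ester F6. HF·pyridine in THF/pyridine then removes all three silyl groups to give 28.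

Further compounds
F1 | step 6 | methyl [(2R,3R,4aR)-2,3-(isopropylidenedioxy)-4a-methyl-8a-[2-(phenylsulfonyl)ethylidene]cyclohexan-4a-yl]acetate (ring A only, core locants) | COC(=O)C[C@@]1(C)C[C@H]2OC(C)(C)O[C@@H]2CC1=CCS(=O)(=O)c3ccccc3
F2 | step 10 | (2R,3R,4aR,5S)-2,3-(isopropylidenedioxy)-4a,5-dimethyl-3,4,4a,5-tetrahydronaphthalen-6(2H)-one | O=C1C=CC2=C[C@H]3OC(C)(C)O[C@@H]3C[C@]2(C)[C@@H]1C
F3 | step 19 | (2R,3R,4aR,5R)-2,3-dihydroxy-4a,5-dimethyl-3,4,4a,5-tetrahydronaphthalen-6(2H)-one | O=C1C=CC2=C[C@@H](O)[C@H](O)C[C@]2(C)[C@H]1C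
F4 | step 19 | (2R,3R,4aR,5R)-4a,5-dimethyl-2,3-bis[(triethylsilyl)oxy]-3,4,4a,5-tetrahydronaphthalen-6(2H)-one | O=C1C=CC2=C[C@@H](O[Si](CC)(CC)CC)[C@H](O[Si](CC)(CC)CC)C[C@]2(C)[C@H]1C
F5 | step 19 | (2R,3R,4aR,5R,6S)-4a,5-dimethyl-2,3-bis[(triethylsilyl)oxy]-2,3,4,4a,5,6-hexahydronaphthalen-6-ol | O[C@H]1C=CC2=C[C@@H](O[Si](CC)(CC)CC)[C@H](O[Si](CC)(CC)CC)C[C@]2(C)[C@H]1C
F6 | step 19 | (2R,3R,4aR,5R,6S)-4a,5-dimethyl-2,3-bis[(triethylsilyl)oxy]-2,3,4,4a,5,6-hexahydronaphthalen-6-yl (2E,4E,6S,7S)-6-methyl-7-[(triethylsilyl)oxy]octa-2,4-dienoate | C[C@H](O[Si](CC)(CC)CC)[C@@H](C)/C=C/C=C/C(=O)O[C@H]1C=CC2=C[C@@H](O[Si](CC)(CC)CC)[C@H](O[Si](CC)(CC)CC)C[C@]2(C)[C@H]1C
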